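**Retrosynthetic overview**

1. Target 20 ⇐ prenyl ketone 19 (Schenck ene reaction gives the tertiary hydroperoxide and the E-enone) ⇐ epoxy ketone 15 (hydroxylation and esterification at C3; side-chain C–OSi → C=O).
2. 15 ⇐ acyclic (3S,5R)-5-chloro-6-oxoheptanal 13: a carbene-catalysed aldehyde–ketone benzoin reaction closes the cyclohexanone by making the C2(=O)–C1 bond of the 7-oxabicyclo[4.1.0]heptan-2-one, and in the same flask the new tertiary alkoxide displaces chloride to close the oxirane (ring order: carbocycle, then epoxide).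
3. Enabling feature: the ketone carbon C2 is bonded to the fully substituted oxirane carbon C1 (CH3, O7), whose oxygen bridges to C6. This is a tertiary α-ketol masked as an epoxide, so C2 can come from an aldehyde (acyl anion), C1 from a methyl ketone carbonyl and C6 from a chloride-bearing carbon.
4. 13 ⇐ lactone 7 (lactol, one-carbon Wittig homologation, organocatalytic α-chlorination, CH3MgBr, double oxidation); 7 ⇐ alkenylboronate 5 + 5,6-dihydro-2H-pyran-2-one 6 by rhodium-catalysed asymmetric conjugate addition (sets C4 of the core; the lactone ring is only a carrier).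
5. 5 ⇐ 4-methylpent-3-en-1-ol 1 (oxidation, ethynylation, silylation, copper-catalysed α-borylation).

Key step: step 11

Remarks (assumptions on the chemistry): TBS = tert-butyldimethylsilyl; the side-chain carbinol carbon made in step 2 and the methyl carbinol carbon made in step 9 are temporary stereocentres, carried as both epimers (left open in names and SMILES) and erased by oxidation in steps 15 and 10; the catalyst antipodes in steps 5 and 8 follow the usual models ((S)-BINAP–rhodium for the (4S) lactone, (2S,5S)-2,5-diphenylpyrrolidine for the (2R) chloride), and the other antipode is taken if a sense of induction proves opposite.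

**Route**

Step 1
Reactants: 1 4-methylpent-3-en-1-ol
Product: 2 4-methylpent-3-enal
Conditions: Dess–Martin periodinane (1.2 equiv), NaHCO3, CH2Cl2, 0 to 23 °C; used as a dried solution
Reagents that add atoms: none
Why: Dess–Martin oxidation of a primary alcohol is mild and non-basic, so the β,γ-double bond should stay out of conjugation.

Step 2
Reactants: 2 4-methylpent-3-enal
Product: 3 6-methylhept-5-en-1-yn-3-ol
Conditions: HC≡CMgBr (1.3 equiv), THF, −78 to 0 °C
Reagents that add atoms: ethynylmagnesium bromide, C#C[Mg]Br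
Why: 1,2-Addition of an alkynyl Grignard reagent to an aldehyde is reliable at low temperature, and the new carbinol centre needs no control because it is oxidised to the ketone in step 15.

Step 3
Reactants: 3 6-methylhept-5-en-1-yn-3-ol
Product: 4 tert-butyldimethyl[(6-methylhept-5-en-1-yn-3-yl)oxy]silane
Conditions: t-BuMe2SiCl (1.2 equiv), imidazole (2 equiv), DMF, 23 °C
Reagents that add atoms: tert-butyldimethylsilyl chloride, CC(C)(C)[Si](C)(C)Cl
Why: Silyl ether formation masks the alcohol, and with it the future side-chain ketone, which as an enone would be a Stetter or benzoin acceptor in step 11.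

Step 4
Reactants: 4 silyl ether of the alkynol
Product: 5 tert-butyldimethyl{[6-methyl-2-(4,4,5,5-tetramethyl-1,3,2-dioxaborolan-2-yl)hepta-1,5-dien-3-yl]oxy}silane
Conditions: CuCl (5 mol%), 1,3-bis(2,4,6-trimethylphenyl)-4,5-dihydroimidazolium chloride (5 mol%), NaOC(CH3)3 (15 mol%), bis(pinacolato)diboron (1.1 equiv), CH3OH (2 equiv), THF, −15 to 23 °C
Reagents that add atoms: bis(pinacolato)diboron, CC1(C)OB(OC1(C)C)B1OC(C)(C)C(C)(C)O1
Why: Copper-catalysed protoboration of a terminal alkyne (boryl–copper addition, then protonation by methanol) with an N-aryl carbene ligand places boron on the internal carbon of propargylic ethers and should give the 1,1-disubstituted alkenylboronate.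

Step 5
Reactants: 5 alkenylboronate (1.8 equiv); 6 5,6-dihydro-2H-pyran-2-one
Product: 7 (4S)-4-[3-(TBSO)-6-methylhepta-1,5-dien-2-yl]oxan-2-one
Conditions: [Rh(OH)(C8H12)]2 (C8H12 = 1,5-cyclooctadiene, 2.5 mol%), (S)-2,2'-bis(diphenylphosphino)-1,1'-binaphthyl (5.5 mol%), 1,4-dioxane/H2O (10:1), 50 °C
Reagents that add atoms: none
Why: Hayashi–Miyaura rhodium-catalysed asymmetric 1,4-addition of an alkenylboron reagent to an α,β-unsaturated lactone, in which the (S)-BINAP–rhodium alkenyl species inserts one enantioface of the enoate and so sets the (4S) centre, the future C4 of the core.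

Step 6
Reactants: 7 lactone
Product: 8 (4S)-4-[3-(TBSO)-6-methylhepta-1,5-dien-2-yl]oxan-2-ol
Conditions: i-Bu2AlH (1.1 equiv), CH2Cl2, −78 °C; sodium potassium tartrate work-up
Reagents that add atoms: none
Why: Partial reduction of a δ-lactone with i-Bu2AlH stops at the lactol because the tetrahedral aluminate is stable at −78 °C.

Step 7
Reactants: 8 lactol
Product: 10 (4R)-6-hydroxy-4-[3-(TBSO)-6-methylhepta-1,5-dien-2-yl]hexanal, via methyl enol ether 9 (not isolated)
Conditions: Ph3P(CH2OCH3)Cl (3.0 equiv), KN(SiMe3)2 (2.9 equiv), THF, 0 to 23 °C; then 1 M aq HCl/THF (1:5), 0 to 23 °C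
Reagents that add atoms: (methoxymethyl)triphenylphosphonium chloride, COC[P+](c1ccccc1)(c1ccccc1)c1ccccc1.[Cl-]; water, O
Why: Wittig methoxymethylenation of the open hydroxy-aldehyde form of the lactol followed by acid hydrolysis of the enol ether is the standard one-carbon aldehyde homologation and moves the carbonyl to the position from which the chloride can be installed.

Step 8
Reactants: 10 hydroxy aldehyde
Product: 11 (2R,4S)-2-chloro-6-hydroxy-4-[3-(TBSO)-6-methylhepta-1,5-dien-2-yl]hexanal
Conditions: N-chlorosuccinimide (1.2 equiv), (2S,5S)-2,5-diphenylpyrrolidine (10 mol%), CH2Cl2, 0 °C; used without chromatography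
Reagents that add atoms: N-chlorosuccinimide, O=C1CCC(=O)N1Cl
Why: Enamine-catalysed asymmetric α-chlorination of an aldehyde, in which the C2-symmetric pyrrolidine shields one enamine face so that the (2R) centre is set under catalyst control while the remote stereocentre, hydroxyl and alkenes are spectators.

Step 9
Reactants: 11 α-chloro aldehyde
Product: 12 (3S,5R)-5-chloro-3-[3-(TBSO)-6-methylhepta-1,5-dien-2-yl]heptane-1,6-diol
Conditions: CH3MgBr (3.5 equiv), THF, −78 °C
Reagents that add atoms: methylmagnesium bromide, C[Mg]Br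
Why: Grignard addition to an α-chloro aldehyde at −78 °C is faster than enolisation, so the chlorinated centre should be retained, and the new methyl carbinol centre (mainly anti by the Cornforth model) is immaterial because it is oxidised in step 10.

Step 10
Reactants: 12 chlorohydrin diol
Product: 13 (3S,5R)-5-chloro-3-[3-(TBSO)-6-methylhepta-1,5-dien-2-yl]-6-oxoheptanal
Conditions: Dess–Martin periodinane (3 equiv), NaHCO3, CH2Cl2, 0 to 23 °C; used at once
Reagents that add atoms: none
Why: Dess–Martin oxidation converts the primary and the secondary alcohol in one operation under buffered, non-basic conditions that should not epimerise the α-chloro ketone.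

Step 11
Reactants: 13 chloro keto aldehyde
Product: 15 (1S,4R,6S)-1-methyl-4-[3-(TBSO)-6-methylhepta-1,5-dien-2-yl]-7-oxabicyclo[4.1.0]heptan-2-one, via chlorohydrin ketol 14 (not isolated)
Conditions: 2-(pentafluorophenyl)-6,7-dihydro-5H-pyrrolo[2,1-c][1,2,4]triazol-2-ium tetrafluoroborate (15 mol%), i-Pr2NEt (1.2 equiv), CH2Cl2 (0.02 M), 23 °C; then K2CO3 (2 equiv), CH3OH, 0 °C
Reagents that add atoms: none
Why: Proposed new method: the triazolylidene adds to the aldehyde of 13 to give the enaminol acyl-anion equivalent, which attacks the activated α-chloro methyl ketone (intramolecular crossed aldehyde–ketone benzoin reaction, the closest known reaction type, established for keto aldehydes that close to 2-hydroxy-2-methylcyclohexanones), and the tertiary alkoxide of ketol 14 then displaces the neighbouring chloride as in the second half of a Darzens reaction, so that an acyclic keto aldehyde should become the epoxy ketone in one flask. The cyclohexanone closes by 6-exo-trig attack of the acyl-anion carbon on the ketone carbonyl and the oxirane by 3-exo-tet displacement. The new fully substituted carbon is set in a chair-like transition state with the large side chain equatorial, hence the C–Cl bond axial, the methyl group equatorial and the carbonyl oxygen axial and anti to chlorine (dipole-minimised Cornforth arrangement), which places O and Cl trans-diaxial; the epoxide CH carbon then arises by inversion of the catalyst-installed (R)-chloride, so the oxirane ends up cis to the side chain. The step needs chemoselectivity (carbene addition to the aldehyde instead of alkylation or reduction at C–Cl, benzoin instead of aldol or Favorskii chemistry) and the trans relationship of O and Cl: a secondary chloride, a hindered electron-poor N-aryl carbene and a non-nucleophilic amine in the first stage address the former, and the (5R) configuration relative to (3S) secures the latter. Because the benzoin step is reversible under the carbene whereas oxirane closure is not, a minor cis-chlorohydrin can return and be funnelled to 15, and the product, having no free hydroxyl, cannot undergo retro-benzoin cleavage.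

Step 12
Reactants: 15 epoxy ketone
Product: 16 (1S,3S,4S,6S)-3-hydroxy-1-methyl-4-[3-(TBSO)-6-methylhepta-1,5-dien-2-yl]-7-oxabicyclo[4.1.0]heptan-2-one
Conditions: KN(SiMe3)2 (1.2 equiv), THF, −78 °C; then 2-(phenylsulfonyl)-3-phenyloxaziridine (1.4 equiv), −78 °C
Reagents that add atoms: 2-(phenylsulfonyl)-3-phenyloxaziridine, O=S(=O)(c1ccccc1)N1OC1c1ccccc1
Why: Enolate α-hydroxylation with an N-sulfonyloxaziridine: only C3 can be deprotonated (C1 is fully substituted), and oxygen should be transferred to the enolate face anti to the adjacent C4 side chain, giving the trans (3S) alcohol, which is also the more stable diequatorial epimer.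

Step 13
Reactants: 16 α-hydroxy ketone
Product: 17 (1S,3S,4S,6S)-1-methyl-2-oxo-4-[3-(TBSO)-6-methylhepta-1,5-dien-2-yl]-7-oxabicyclo[4.1.0]heptan-3-yl 3-methylbutanoate
Conditions: 3-methylbutanoyl chloride (1.5 equiv), pyridine, 4-(dimethylamino)pyridine (10 mol%), CH2Cl2, 0 °C
Reagents that add atoms: 3-methylbutanoyl chloride, CC(C)CC(=O)Cl
Why: Acyl-transfer esterification of the secondary α-hydroxy ketone under 4-(dimethylamino)pyridine catalysis takes place at oxygen and leaves the stereocentres untouched.

Step 14
Reactants: 17 silyl ether ester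
Product: 18 (1S,3S,4S,6S)-4-(3-hydroxy-6-methylhepta-1,5-dien-2-yl)-1-methyl-2-oxo-7-oxabicyclo[4.1.0]heptan-3-yl 3-methylbutanoate
Conditions: HF·pyridine, pyridine/THF, 0 to 23 °C
Reagents that add atoms: none
Why: Fluoride-mediated cleavage of the silyl ether with buffered HF·pyridine is compatible with the ester, the α-acyloxy ketone and the electron-poor epoxide.

Step 15
Reactants: 18 allylic alcohol
Product: 19 (1S,3S,4S,6S)-1-methyl-4-(6-methyl-3-oxohepta-1,5-dien-2-yl)-2-oxo-7-oxabicyclo[4.1.0]heptan-3-yl 3-methylbutanoate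
Conditions: Dess–Martin periodinane (1.5 equiv), NaHCO3, CH2Cl2, 0 °C; used directly
Reagents that add atoms: none
Why: Dess–Martin oxidation of the allylic alcohol gives the cross-conjugated enone under buffered neutral conditions that should leave the β,γ-unsaturated prenyl unit unconjugated, and it erases the temporary carbinol centre.

Step 16
Reactants: 19 prenyl ketone
Product: 20 (1S,3S,4S,6S)-4-[(4E)-6-hydroperoxy-6-methyl-3-oxohepta-1,4-dien-2-yl]-1-methyl-2-oxo-7-oxabicyclo[4.1.0]heptan-3-yl 3-methylbutanoate
Conditions: O2, 5,10,15,20-tetraphenylporphyrin (1 mol%), visible light, CH2Cl2, −20 °C; no reductive work-up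
Reagents that add atoms: dioxygen, O=O
Why: Schenck ene reaction, in which singlet oxygen should attack only the electron-rich trisubstituted alkene, abstract the activated hydrogen between carbonyl and alkene on the more crowded side (cis effect) and, by the double-bond shift, give the tertiary allylic hydroperoxide and the conjugated (E)-enone.

**Compound list**

1 | 4-methylpent-3-en-1-ol | CC(C)=CCCO | starting material
2 | 4-methylpent-3-enal | CC(C)=CCC=O | intermediate
3 | 6-methylhept-5-en-1-yn-3-ol (both enantiomers) | C#CC(O)CC=C(C)C | intermediate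
4 | tert-butyldimethyl[(6-methylhept-5-en-1-yn-3-yl)oxy]silane (both enantiomers) | C#CC(O[Si](C)(C)C(C)(C)C)CC=C(C)C | intermediate
5 | tert-butyldimethyl{[6-methyl-2-(4,4,5,5-tetramethyl-1,3,2-dioxaborolan-2-yl)hepta-1,5-dien-3-yl]oxy}silane (both enantiomers) | C=C(B1OC(C)(C)C(C)(C)O1)C(O[Si](C)(C)C(C)(C)C)CC=C(C)C | intermediate
6 | 5,6-dihydro-2H-pyran-2-one | O=C1C=CCCO1 | starting material
7 | (4S)-4-[3-(TBSO)-6-methylhepta-1,5-dien-2-yl]oxan-2-one (side-chain carbinol epimers) | O=C1C[C@@H](C(=C)C(O[Si](C)(C)C(C)(C)C)CC=C(C)C)CCO1 | intermediate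
8 | (4S)-4-[3-(TBSO)-6-methylhepta-1,5-dien-2-yl]oxan-2-ol (lactol, both anomers) | OC1C[C@@H](C(=C)C(O[Si](C)(C)C(C)(C)C)CC=C(C)C)CCO1 | intermediate
9 | (3R)-6-methoxy-3-[3-(TBSO)-6-methylhepta-1,5-dien-2-yl]hex-5-en-1-ol (E and Z enol ether, not isolated) | COC=CC[C@@H](C(=C)C(O[Si](C)(C)C(C)(C)C)CC=C(C)C)CCO | intermediate
10 | (4R)-6-hydroxy-4-[3-(TBSO)-6-methylhepta-1,5-dien-2-yl]hexanal | O=CCC[C@@H](C(=C)C(O[Si](C)(C)C(C)(C)C)CC=C(C)C)CCO | intermediate
11 | (2R,4S)-2-chloro-6-hydroxy-4-[3-(TBSO)-6-methylhepta-1,5-dien-2-yl]hexanal | O=C[C@H](Cl)C[C@@H](C(=C)C(O[Si](C)(C)C(C)(C)C)CC=C(C)C)CCO | intermediate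
12 | (3S,5R)-5-chloro-3-[3-(TBSO)-6-methylhepta-1,5-dien-2-yl]heptane-1,6-diol (C6 epimers) | CC(O)[C@H](Cl)C[C@@H](C(=C)C(O[Si](C)(C)C(C)(C)C)CC=C(C)C)CCO | intermediate
13 | (3S,5R)-5-chloro-3-[3-(TBSO)-6-methylhepta-1,5-dien-2-yl]-6-oxoheptanal | CC(=O)[C@H](Cl)C[C@@H](C(=C)C(O[Si](C)(C)C(C)(C)C)CC=C(C)C)CC=O | intermediate
14 | (2R,3R,5S)-3-chloro-2-hydroxy-2-methyl-5-[3-(TBSO)-6-methylhepta-1,5-dien-2-yl]cyclohexan-1-one (not isolated) | O=C1[C@@](C)(O)[C@H](Cl)C[C@@H](C(=C)C(O[Si](C)(C)C(C)(C)C)CC=C(C)C)C1 | intermediate
15 | (1S,4R,6S)-1-methyl-4-[3-(TBSO)-6-methylhepta-1,5-dien-2-yl]-7-oxabicyclo[4.1.0]heptan-2-one | C=C(C(O[Si](C)(C)C(C)(C)C)CC=C(C)C)[C@@H]1C[C@@H]2O[C@]2(C)C(=O)C1 | intermediate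
16 | (1S,3S,4S,6S)-3-hydroxy-1-methyl-4-[3-(TBSO)-6-methylhepta-1,5-dien-2-yl]-7-oxabicyclo[4.1.0]heptan-2-one | C=C(C(O[Si](C)(C)C(C)(C)C)CC=C(C)C)[C@@H]1C[C@@H]2O[C@]2(C)C(=O)[C@H]1O | intermediate
17 | (1S,3S,4S,6S)-1-methyl-2-oxo-4-[3-(TBSO)-6-methylhepta-1,5-dien-2-yl]-7-oxabicyclo[4.1.0]heptan-3-yl 3-methylbutanoate | C=C(C(O[Si](C)(C)C(C)(C)C)CC=C(C)C)[C@@H]1C[C@@H]2O[C@]2(C)C(=O)[C@H]1OC(=O)CC(C)C | intermediate
18 | (1S,3S,4S,6S)-4-(3-hydroxy-6-methylhepta-1,5-dien-2-yl)-1-methyl-2-oxo-7-oxabicyclo[4.1.0]heptan-3-yl 3-methylbutanoate | C=C(C(O)CC=C(C)C)[C@@H]1C[C@@H]2O[C@]2(C)C(=O)[C@H]1OC(=O)CC(C)C | intermediate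
19 | (1S,3S,4S,6S)-1-methyl-4-(6-methyl-3-oxohepta-1,5-dien-2-yl)-2-oxo-7-oxabicyclo[4.1.0]heptan-3-yl 3-methylbutanoate | C=C(C(=O)CC=C(C)C)[C@@H]1C[C@@H]2O[C@]2(C)C(=O)[C@H]1OC(=O)CC(C)C | intermediate
20 | (1S,3S,4S,6S)-4-[(4E)-6-hydroperoxy-6-methyl-3-oxohepta-1,4-dien-2-yl]-1-methyl-2-oxo-7-oxabicyclo[4.1.0]heptan-3-yl 3-methylbutanoate (CNP0241468.1) | C=C(C(=O)/C=C/C(C)(C)OO)[C@@H]1C[C@@H]2O[C@]2(C)C(=O)[C@H]1OC(=O)CC(C)C | target

**Step count and risk**

Total step count: 16. Longest linear sequence: 16 steps (1 to 20).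

Steps most likely to fail:

1. Step 11 (proposed new method). The carbene may be consumed by alkylation at the secondary C–Cl bond, the chlorine-bearing carbon may epimerise, 13 may divert into aldol or Favorskii-type chemistry before the benzoin event, or the tertiary alkoxide may fail to close. The fallback uses known chemistry, makes the same ring bond by an intramolecular Nozaki–Hiyama–Kishi reaction and the epoxide by hydroxyl-directed epoxidation; it sets out from lactol 8 and comes back at epoxy ketone 15. Stork–Zhao olefination of 8 ((1-iodoethyl)triphenylphosphonium iodide, NaN(SiMe3)2, THF, −78 °C) should give the (Z)-iodoalkenol F1, and Dess–Martin oxidation the (Z)-iodoalkenal F2. CrCl2 with catalytic NiCl2 in DMSO at high dilution should close the ring to the cyclohexenol F3, whose hydroxyl is expected cis to the side chain (both pseudo-equatorial in the chair-like transition state). VO(C5H7O2)2 (vanadyl acetylacetonate) with t-BuOOH should deliver the epoxide syn to the hydroxyl, giving the epoxy alcohol F4, and Dess–Martin oxidation of F4 gives 15.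

2. Step 16. Site selectivity of hydrogen abstraction in the ene reaction may be poor (geminal methyl groups instead of the methylene between carbonyl and alkene), giving the isomeric secondary hydroperoxide. The fallback goes from 19 directly to 20 and creates no new compound (F0): initiated autoxidation with ground-state oxygen (O2, catalytic 2,2'-azobis(4-methoxy-2,4-dimethylvaleronitrile), CH3CN, 30 °C). The radical formed by abstraction of the doubly activated hydrogen is trapped reversibly by oxygen and should settle as the conjugated tertiary peroxyl radical, so the hydroperoxide position is fixed by dienyl-radical thermodynamics and not by the ene transition state; this is the known autoxidation of β,γ-unsaturated ketones to γ-hydroperoxy enones.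

3. Step 12. Facial selectivity of oxygen transfer to the potassium enolate may be poor, or the α,β-epoxy ketone may degrade under strong base (including addition of the enolate to the sulfonimine by-product). The fallback is base-free enamine catalysis, setting out from 15 and coming back at 16: D-proline (30 mol%) and nitrosobenzene in DMSO at 23 °C should give the α-anilinooxy ketone F5, with the new centre set by the catalyst (by analogy with the (R)-selectivity of L-proline on cyclohexanone). CuSO4·5H2O (30 mol%) in CH3OH at 0 °C then cleaves the N–O bond to 16.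

**Further compounds**

F1 | step 11 | (3R,5Z)-6-iodo-3-[3-(TBSO)-6-methylhepta-1,5-dien-2-yl]hept-5-en-1-ol | C/C(I)=C/C[C@@H](C(=C)C(O[Si](C)(C)C(C)(C)C)CC=C(C)C)CCO
F2 | step 11 | (3R,5Z)-6-iodo-3-[3-(TBSO)-6-methylhepta-1,5-dien-2-yl]hept-5-enal | C/C(I)=C/C[C@@H](C(=C)C(O[Si](C)(C)C(C)(C)C)CC=C(C)C)CC=O
F3 | step 11 | (1R,5R)-2-methyl-5-[3-(TBSO)-6-methylhepta-1,5-dien-2-yl]cyclohex-2-en-1-ol (hydroxyl cis to the side chain) | CC1=CC[C@@H](C(=C)C(O[Si](C)(C)C(C)(C)C)CC=C(C)C)C[C@H]1O
F4 | step 11 | (1R,2R,4S,6S)-1-methyl-4-[3-(TBSO)-6-methylhepta-1,5-dien-2-yl]-7-oxabicyclo[4.1.0]heptan-2-ol (hydroxyl, epoxide and side chain all cis) | C=C(C(O[Si](C)(C)C(C)(C)C)CC=C(C)C)[C@@H]1C[C@@H]2O[C@]2(C)[C@H](O)C1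
F0 | step 16 | none | none
F5 | step 12 | (1S,3S,4S,6S)-3-(anilinooxy)-1-methyl-4-[3-(TBSO)-6-methylhepta-1,5-dien-2-yl]-7-oxabicyclo[4.1.0]heptan-2-one | C=C(C(O[Si](C)(C)C(C)(C)C)CC=C(C)C)[C@@H]1C[C@@H]2O[C@]2(C)C(=O)[C@H]1ONc1ccccc1
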